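Late in both runs D was falling, to 22.3% in beta and 17.6% in alpha at 25.0 min, lower at the larger charge. So each run had passed a crossing at which the making of D gave way to its loss, and the height of that crossing in the flask was what I set out to reckon.

| flask | Q | X | remark | time |
|---|---|---|---|---|
| beta | 0.34 M | 0.068 M | run made earlier |  |
| alpha | 0.51 M | 0.068 M | run made earlier |  |
| flask | 0.68 M | 0.0680 M |  | 25 min |

| run | time / min | D / % | Q / % |
|---|---|---|---|
| beta | 0.333 | 16.4 | 64.6 |
| beta | 0.667 | 26.4 | 43.6 |
| beta | 1.33 | 34.6 | 24.4 |
| beta | 3.00 | 34.5 | 12.9 |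
| beta | 6.00 | 29.9 | 11.8 |
| beta | 12.0 | 26.0 | 9.9 |
| beta | 25.0 | 22.3 | 10.1 |
| alpha | 0.333 | 17.2 | 64.8 |
| alpha | 0.667 | 26.6 | 43.9 |
| alpha | 1.33 | 31.8 | 25.8 |
| alpha | 3.00 | 28.6 | 16.3 |
| alpha | 6.00 | 24.3 | 12.7 |
| alpha | 12.0 | 21.0 | 11.7 |
| alpha | 25.0 | 17.6 | 10.0 |

(readings scatter by 0.5 percentage points)



- time, not beyond 25 min, at which the flask holds most D
- the amount of D, in percent of the Q charged, at that time
- earliest time at which at least nineteen twentieths of that best amount are there, in min
- latest time at which they still are, in min

The highest readings were 34.6% in beta and 31.8% in alpha, both at 1.33 min. As concentrations they are cD = 0.118 M and 0.162 M, so with more Q charged the percentage fell while cD rose. That gave me a bracket for the flask. Holding the percentage at alpha's reading gave 31.8% for the flask, which I took as my upper bound. Holding cD at alpha's reading gave 23.9%, which I took as my lower bound. To tighten this I read 0.208 from the two runs as the peak exponent, the power of the charge by which the peak percentage falls, an apparent order. Carried from alpha to the flask, it gave 30.0%.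

The forecast, on the ground that D was lost “roughly second order in D”, put 29.5% at 1.1 min, with the window from 0.85 min to 1.65 min. Its peak lay inside my bracket and below my figure.

The flask held most D, 29.2%, at 1.38 min, with the window from 0.915 min to 2.15 min. The height lay 0.80 percentage points below my figure, and the forecast's best time was earlier than the flask's.

Q ⇌ G (K = 3.10, k = 0.00850 s⁻¹); Q + D → L (k = 0.00580 M⁻¹ s⁻¹); Q + X → Z (k = 0.0470 M⁻¹ s⁻¹); Q ⇌ D + J (K = 0.270 M, k = 0.0110 s⁻¹) Carrying the same exponent from the flask's peak to the neighbouring flask with 1.2 M of Q, I reckoned 26.0%. That neighbouring flask peaked at 24.0%.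

The data come from a simulation on assumed constants, noise included.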